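**Plan**

1. Numbering: flavan atoms O1 to C8a (rings A and C), benzofuran atoms primed. The retrosynthesis first cuts the C8–C2' bond (Negishi coupling). In the flavan half it then cuts C2–C3 and O1–C8a together, which leads back to benzaldehyde and a 4-benzyloxy-2-fluoro-6-methoxyacetophenone.
2. Enabling feature: O1 sits on C8a, ortho to C4a, and C4 hangs on C4a. With C4 as a ketone (a helper, removed in step 6) the carbonyl makes C3 a nucleophile (enol silane) and C8a–F an SNAr electrophile at once. The C3–C4–C4a–C8a unit thus acts as a 1,4-dipole that takes up the C=O of benzaldehyde as C2 and O1.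
3. Forward order: ring A is bought as 5-fluororesorcinol and dressed (acylation, chelation-controlled O-benzylation, O-methylation). Ring C closes in step 5, then C4=O is removed and C8 brominated.
4. The benzofuran is made separately from 3-methoxy-2-methylphenol (C–H borylation/oxidation, directed ortho-lithiation/iodination, vinylation and acid closure of the furan ring). The halves are joined at C8–C2' and deprotected.
5. Stereochemistry: C2, the only stereocentre, is set as S in the aldol half of step 5 by a tryptophan-derived oxazaborolidinone catalyst (Si-face attack on benzaldehyde). No later step involves C2.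

Key step: step 5

Remark on the chemistry (assumption): the (R)-tryptophan-derived catalyst is taken to expose the Si face of boron-bound benzaldehyde; if the first experiment shows the opposite sense, the (S)-catalyst is used and nothing else changes.

**Route**

Step 1
Reactants: 1 5-fluorobenzene-1,3-diol
Product: 2 1-(2-fluoro-4,6-dihydroxyphenyl)ethan-1-one
Conditions: AcOH, BF3·OEt2, 90 °C; aqueous work-up
Reagents that add atoms: acetic acid, CC(=O)O
Why: Nencki-type Friedel–Crafts C-acylation of a resorcinol, in which the acyl group enters ortho to one hydroxyl and para to the other (C4 and C6 are equivalent, C2 between the hydroxyls is hindered) and the chelated product is deactivated towards a second acylation.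

Step 2
Reactants: 2 1-(2-fluoro-4,6-dihydroxyphenyl)ethan-1-one
Product: 3 1-[4-(benzyloxy)-2-fluoro-6-hydroxyphenyl]ethan-1-one
Conditions: BnBr (1.05 equiv), K2CO3 (1.1 equiv), acetone, 56 °C
Reagents that add atoms: benzyl bromide, BrCc1ccccc1
Why: Williamson etherification, selective because the hydroxyl para to the acetyl group is the more acidic one and is not tied up in the hydrogen bond to the carbonyl that deactivates the ortho hydroxyl.

Step 3
Reactants: 3 1-[4-(benzyloxy)-2-fluoro-6-hydroxyphenyl]ethan-1-one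
Product: 4 1-[4-(benzyloxy)-2-fluoro-6-methoxyphenyl]ethan-1-one
Conditions: MeI (1.5 equiv), K2CO3, DMF, 40 °C
Reagents that add atoms: iodomethane, CI
Why: Williamson methylation of the remaining chelated hydroxyl under slightly more forcing conditions, with no other nucleophilic site left.

Step 4
Reactants: 4 1-[4-(benzyloxy)-2-fluoro-6-methoxyphenyl]ethan-1-one
Product: 5 ({1-[4-(benzyloxy)-2-fluoro-6-methoxyphenyl]ethenyl}oxy)trimethylsilane
Conditions: Me3SiOTf (1.2 equiv), Et3N (1.5 equiv), CH2Cl2, 0 °C; non-aqueous work-up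
Reagents that add atoms: trimethylsilyl trifluoromethanesulfonate, C[Si](C)(C)OS(=O)(=O)C(F)(F)F
Why: Soft enolisation of a methyl ketone with a silyl triflate and an amine gives the only possible enol silane, and the benzyl ether, methyl ether and aryl fluoride are inert.

Step 5
Reactants: 5 ({1-[4-(benzyloxy)-2-fluoro-6-methoxyphenyl]ethenyl}oxy)trimethylsilane; 6 benzaldehyde
Product: 8 (2S)-7-(benzyloxy)-5-methoxy-2-phenyl-2,3-dihydro-4H-chromen-4-one, via silyl aldolate 7 (not isolated)
Conditions: (4R)-2-butyl-4-(1H-indol-3-ylmethyl)-3-tosyl-1,3,2-oxazaborolidin-5-one (20 mol%), EtCN, −78 °C; then Bu4N[Ph3SiF2] (0.5 equiv), THF, −78 → 0 °C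
Reagents that add atoms: none
Why: Proposed new method: the boron of the oxazaborolidinone binds benzaldehyde and the enol silane 5 adds through C3 in an open Mukaiyama aldol transition state to give the silyl aldolate 7, after which fluoride attacks silicon, the freed alkoxide O1 adds to C8a of the ortho-acyl fluoroarene to give a Meisenheimer anion stabilised by the C4 carbonyl, and the fluoride expelled from C8a unmasks the next molecule of 7. The closest known reaction types are the oxazaborolidinone-catalysed enantioselective Mukaiyama aldol and aldol–dihydropyranone annulation of enol silanes with aldehydes, the fluoride-catalysed condensation of silyl ethers with activated aryl fluorides, and the ketone-activated intramolecular SNAr of 2-fluorophenyl ketones; new is their union in one flask on a 2-fluoroaryl methyl ketone. Ring C closes as a six-membered ring by intramolecular addition–elimination at the aromatic carbon C8a (exo with respect to the C–F bond that is cleaved), so the step is a formal (4+2) annulation of the C3–C4–C4a–C8a unit with the C=O of benzaldehyde. C2 is set in the aldol event by the catalyst, whose indole ring shields one face of the coordinated aldehyde so that C3 attacks the Si face and the S configuration results; the SNAr does not touch C2. The step needs ring closure to outrun retro-aldol cleavage of the alkoxide and enolisation with ring opening of the flavanone, both of which would erode the configuration; this is to be secured by generating the alkoxide only transiently, without added base and at low temperature, and by the fact that both alkoxy groups are meta to C8a and so leave the negative charge of the Meisenheimer anion (on C4a, C6 and C8) undisturbed, while fluoride at C8a is the only leaving group ortho to the carbonyl.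

Step 6
Reactants: 8 (2S)-7-(benzyloxy)-5-methoxy-2-phenyl-2,3-dihydro-4H-chromen-4-one
Product: 10 (2S)-7-(benzyloxy)-5-methoxy-2-phenyl-3,4-dihydro-2H-chromene, via flavan-4-ol 9 (not isolated)
Conditions: NaBH4, THF/MeOH, 0 °C; AcOH quench, solvent exchange; then Et3SiH (5 equiv), CF3CO2H, CH2Cl2, −20 → 0 °C
Reagents that add atoms: none
Why: Borohydride reduction of the ketone followed by ionic hydrogenation (Kursanov–Parnes) of the benzylic alcohol, in which the C4 cation, stabilised by the ortho methoxy and para benzyloxy groups, takes hydride from the silane while C2 lies off the reaction path and the benzyl ether is stable to the acid.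

Step 7
Reactants: 10 (2S)-7-(benzyloxy)-5-methoxy-2-phenyl-3,4-dihydro-2H-chromene
Product: 11 (2S)-7-(benzyloxy)-8-bromo-5-methoxy-2-phenyl-3,4-dihydro-2H-chromene
Conditions: NBS (1.0 equiv), CH2Cl2, −78 → 0 °C
Reagents that add atoms: N-bromosuccinimide, O=C1CCC(=O)N1Br
Why: Electrophilic aromatic bromination of ring A, expected at C8 (between O1 and the 7-benzyloxy group) before C6, in line with the C8-selective bromination known for 5,7-di-O-alkylated flavans.

Step 8
Reactants: 12 3-methoxy-2-methylphenol
Product: 13 (3-methoxy-2-methylphenoxy)tri(propan-2-yl)silane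
Conditions: iPr3SiCl, imidazole, DMF, 25 °C
Reagents that add atoms: chlorotri(propan-2-yl)silane, CC(C)[Si](Cl)(C(C)C)C(C)C
Why: Standard silylation of a phenol, the bulky and poorly coordinating silyl ether being chosen because it offers no unhindered aryl C–H in step 9 and does not direct lithiation in step 11.

Step 9
Reactants: 13 (3-methoxy-2-methylphenoxy)tri(propan-2-yl)silane
Product: 15 3-methoxy-4-methyl-5-{[tri(propan-2-yl)silyl]oxy}phenol, via arylboronate 14 (not isolated)
Conditions: [Ir(OMe)(cod)]2 (1.5 mol%), 4,4'-di-tert-butyl-2,2'-bipyridine (3 mol%), B2pin2 (1.0 equiv), THF, 80 °C; then KHSO5 (as Oxone), acetone/H2O, 25 °C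
Reagents that add atoms: potassium peroxymonosulfate, [K+].[O-]S(=O)(=O)OO
Why: Sterically governed iridium-catalysed aromatic C–H borylation attacks the only C–H without an ortho substituent (C5, meta to both oxygens), and oxidation of the C–B bond in the same flask gives the phenol (one-pot borylation/oxidation).

Step 10
Reactants: 15 3-methoxy-4-methyl-5-{[tri(propan-2-yl)silyl]oxy}phenol
Product: 16 [3-methoxy-5-(methoxymethoxy)-2-methylphenoxy]tri(propan-2-yl)silane
Conditions: MeOCH2Cl, iPr2NEt, CH2Cl2, 0 → 25 °C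
Reagents that add atoms: chloromethyl methyl ether, COCCl
Why: Acetal protection of the phenol, which installs the methoxymethyl ether as a strong directing group for step 11.

Step 11
Reactants: 16 [3-methoxy-5-(methoxymethoxy)-2-methylphenoxy]tri(propan-2-yl)silane
Product: 18 [4-iodo-3-methoxy-5-(methoxymethoxy)-2-methylphenoxy]tri(propan-2-yl)silane, via aryllithium 17 (not isolated)
Conditions: n-BuLi (1.2 equiv), THF, 0 °C; then I2, −78 → 25 °C
Reagents that add atoms: iodine, II
Why: Directed ortho-metalation, in which the C–H between the methoxymethoxy and methoxy groups is acidified and coordinated by both while the other ortho site lies next to the bulky, non-coordinating silyl ether, followed by iodine quench of the aryllithium.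

Step 12
Reactants: 18 [4-iodo-3-methoxy-5-(methoxymethoxy)-2-methylphenoxy]tri(propan-2-yl)silane
Product: 20 [(4-methoxy-5-methyl-1-benzofuran-6-yl)oxy]tri(propan-2-yl)silane, via enol ether 19 (not isolated)
Conditions: Pd(OAc)2 (5 mol%), SPhos (10 mol%), K3PO4, dioxane/H2O (10:1), 80 °C; extraction and solvent exchange; then HCl (1.25 M in MeOH), 50 °C
Reagents that add atoms: (E)-2-(2-ethoxyethenyl)-4,4,5,5-tetramethyl-1,3,2-dioxaborolane, CCO/C=C/B1OC(C)(C)C(C)(C)O1
Why: Suzuki–Miyaura coupling brings in a two-carbon enol ether (masked acetaldehyde), and acid then removes the methoxymethyl group and protonates the enol ether so that the phenol adds to the oxocarbenium ion and loss of ethanol aromatises the furan ring (closure at O1'–C2').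

Step 13
Reactants: 20 [(4-methoxy-5-methyl-1-benzofuran-6-yl)oxy]tri(propan-2-yl)silane; 11 (2S)-7-(benzyloxy)-8-bromo-5-methoxy-2-phenyl-3,4-dihydro-2H-chromene
Product: 23 {[2-((2S)-7-(benzyloxy)-5-methoxy-2-phenyl-3,4-dihydro-2H-chromen-8-yl)-4-methoxy-5-methyl-1-benzofuran-6-yl]oxy}tri(propan-2-yl)silane, via 2-lithiobenzofuran 21 (not isolated), via benzofuranylzinc chloride 22 (not isolated)
Conditions: 20 (1.3 equiv), n-BuLi, THF, −78 °C; ZnCl2, −78 → 25 °C; then 11, Pd2(dba)3 (2.5 mol%), XPhos (10 mol%), THF, 65 °C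
Reagents that add atoms: none
Why: Benzofurans are lithiated at C2', the most acidic C–H next to the ring oxygen, and transmetalation to zinc followed by Negishi coupling with a bulky biarylphosphine ligand is a reaction type that tolerates di-ortho-substituted, electron-rich aryl bromides.

Step 14
Reactants: 23 {[2-((2S)-7-(benzyloxy)-5-methoxy-2-phenyl-3,4-dihydro-2H-chromen-8-yl)-4-methoxy-5-methyl-1-benzofuran-6-yl]oxy}tri(propan-2-yl)silane
Product: 24 2-[(2S)-7-(benzyloxy)-5-methoxy-2-phenyl-3,4-dihydro-2H-chromen-8-yl]-4-methoxy-5-methyl-1-benzofuran-6-ol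
Conditions: Bu4NF (1.2 equiv), THF, 0 °C; aq. NH4Cl
Reagents that add atoms: none
Why: Fluoride-mediated cleavage of the aryl silyl ether, to which the benzyl ether, the methyl ethers and the flavan are inert.

Step 15
Reactants: 24 2-[(2S)-7-(benzyloxy)-5-methoxy-2-phenyl-3,4-dihydro-2H-chromen-8-yl]-4-methoxy-5-methyl-1-benzofuran-6-ol
Product: 25 2-[(2S)-7-hydroxy-5-methoxy-2-phenyl-3,4-dihydro-2H-chromen-8-yl]-4-methoxy-5-methyl-1-benzofuran-6-ol
Conditions: H2 (1 atm), Pd/C (10 wt%), EtOAc/MeOH, 25 °C
Reagents that add atoms: none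
Why: Hydrogenolysis of the benzyl aryl ether under mild conditions, under which the hindered 2-arylbenzofuran double bond and the flavan C2–O1 bond are expected to survive if the reaction is stopped at full conversion.

**Compound list**

1 | 5-fluorobenzene-1,3-diol | Oc1cc(O)cc(F)c1 | starting material
2 | 1-(2-fluoro-4,6-dihydroxyphenyl)ethan-1-one | CC(=O)c1c(O)cc(O)cc1F | intermediate
3 | 1-[4-(benzyloxy)-2-fluoro-6-hydroxyphenyl]ethan-1-one | CC(=O)c1c(O)cc(OCc2ccccc2)cc1F | intermediate
4 | 1-[4-(benzyloxy)-2-fluoro-6-methoxyphenyl]ethan-1-one | CC(=O)c1c(OC)cc(OCc2ccccc2)cc1F | intermediate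
5 | ({1-[4-(benzyloxy)-2-fluoro-6-methoxyphenyl]ethenyl}oxy)trimethylsilane | C=C(O[Si](C)(C)C)c1c(OC)cc(OCc2ccccc2)cc1F | intermediate
6 | benzaldehyde | O=Cc1ccccc1 | starting material
7 | (3S)-1-[4-(benzyloxy)-2-fluoro-6-methoxyphenyl]-3-phenyl-3-[(trimethylsilyl)oxy]propan-1-one | O=C(C[C@H](O[Si](C)(C)C)c1ccccc1)c1c(OC)cc(OCc2ccccc2)cc1F | intermediate (not isolated)
8 | (2S)-7-(benzyloxy)-5-methoxy-2-phenyl-2,3-dihydro-4H-chromen-4-one | COc1cc(OCc2ccccc2)cc2c1C(=O)C[C@@H](c1ccccc1)O2 | intermediate
9 | (2S)-7-(benzyloxy)-5-methoxy-2-phenyl-3,4-dihydro-2H-chromen-4-ol, both C4 epimers | COc1cc(OCc2ccccc2)cc2c1C(O)C[C@@H](c1ccccc1)O2 | intermediate (not isolated)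
10 | (2S)-7-(benzyloxy)-5-methoxy-2-phenyl-3,4-dihydro-2H-chromene | COc1cc(OCc2ccccc2)cc2c1CC[C@@H](c1ccccc1)O2 | intermediate
11 | (2S)-7-(benzyloxy)-8-bromo-5-methoxy-2-phenyl-3,4-dihydro-2H-chromene | COc1cc(OCc2ccccc2)c(Br)c2c1CC[C@@H](c1ccccc1)O2 | intermediate
12 | 3-methoxy-2-methylphenol | COc1cccc(O)c1C | starting material
13 | (3-methoxy-2-methylphenoxy)tri(propan-2-yl)silane | COc1cccc(O[Si](C(C)C)(C(C)C)C(C)C)c1C | intermediate
14 | [3-methoxy-2-methyl-5-(4,4,5,5-tetramethyl-1,3,2-dioxaborolan-2-yl)phenoxy]tri(propan-2-yl)silane | COc1cc(B2OC(C)(C)C(C)(C)O2)cc(O[Si](C(C)C)(C(C)C)C(C)C)c1C | intermediate (not isolated)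
15 | 3-methoxy-4-methyl-5-{[tri(propan-2-yl)silyl]oxy}phenol | COc1cc(O)cc(O[Si](C(C)C)(C(C)C)C(C)C)c1C | intermediate
16 | [3-methoxy-5-(methoxymethoxy)-2-methylphenoxy]tri(propan-2-yl)silane | COCOc1cc(OC)c(C)c(O[Si](C(C)C)(C(C)C)C(C)C)c1 | intermediate
17 | [2-methoxy-6-(methoxymethoxy)-3-methyl-4-{[tri(propan-2-yl)silyl]oxy}phenyl]lithium | COCOc1c([Li])c(OC)c(C)c(O[Si](C(C)C)(C(C)C)C(C)C)c1 | intermediate (not isolated)
18 | [4-iodo-3-methoxy-5-(methoxymethoxy)-2-methylphenoxy]tri(propan-2-yl)silane | COCOc1c(I)c(OC)c(C)c(O[Si](C(C)C)(C(C)C)C(C)C)c1 | intermediate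
19 | {4-[(E)-2-ethoxyethenyl]-3-methoxy-5-(methoxymethoxy)-2-methylphenoxy}tri(propan-2-yl)silane | COCOc1c(/C=C/OCC)c(OC)c(C)c(O[Si](C(C)C)(C(C)C)C(C)C)c1 | intermediate (not isolated)
20 | [(4-methoxy-5-methyl-1-benzofuran-6-yl)oxy]tri(propan-2-yl)silane | COc1c(C)c(O[Si](C(C)C)(C(C)C)C(C)C)cc2occc12 | intermediate
21 | (4-methoxy-5-methyl-6-{[tri(propan-2-yl)silyl]oxy}-1-benzofuran-2-yl)lithium | COc1c(C)c(O[Si](C(C)C)(C(C)C)C(C)C)cc2oc([Li])cc12 | intermediate (not isolated)
22 | chloro(4-methoxy-5-methyl-6-{[tri(propan-2-yl)silyl]oxy}-1-benzofuran-2-yl)zinc | COc1c(C)c(O[Si](C(C)C)(C(C)C)C(C)C)cc2oc([Zn]Cl)cc12 | intermediate (not isolated)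
23 | {[2-((2S)-7-(benzyloxy)-5-methoxy-2-phenyl-3,4-dihydro-2H-chromen-8-yl)-4-methoxy-5-methyl-1-benzofuran-6-yl]oxy}tri(propan-2-yl)silane | COc1cc(OCc2ccccc2)c(-c2cc3c(OC)c(C)c(O[Si](C(C)C)(C(C)C)C(C)C)cc3o2)c2c1CC[C@@H](c1ccccc1)O2 | intermediate
24 | 2-[(2S)-7-(benzyloxy)-5-methoxy-2-phenyl-3,4-dihydro-2H-chromen-8-yl]-4-methoxy-5-methyl-1-benzofuran-6-ol | COc1cc(OCc2ccccc2)c(-c2cc3c(OC)c(C)c(O)cc3o2)c2c1CC[C@@H](c1ccccc1)O2 | intermediate
25 | 2-[(2S)-7-hydroxy-5-methoxy-2-phenyl-3,4-dihydro-2H-chromen-8-yl]-4-methoxy-5-methyl-1-benzofuran-6-ol | COc1cc(O)c(-c2cc3c(OC)c(C)c(O)cc3o2)c2c1CC[C@@H](c1ccccc1)O2 | target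

**Count and risks**

Total step count: 15.
Longest linear sequence: 10 steps (steps 1 to 7, then 13 to 15).

Steps most likely to fail:

Step 5 (proposed method). Retro-aldol cleavage of the fluoride-generated alkoxide, or a ring closure that is too slow, could lower the yield or erode the configuration at C2. The fallback uses known chemistry and sets out from 4. Crossed Claisen condensation of 4 with methyl benzoate (NaH, THF, 65 °C) should give 1-[4-(benzyloxy)-2-fluoro-6-methoxyphenyl]-3-phenylpropane-1,3-dione F1. Intramolecular SNAr of the enolate oxygen at the fluoro carbon (K2CO3, DMF, 100 °C) should then give 7-(benzyloxy)-5-methoxy-2-phenyl-4H-chromen-4-one F2, so the same two bonds are still made together. The C2=C3 bond of F2 is then hydrogenated asymmetrically with a chiral ruthenium N-heterocyclic carbene catalyst made from [Ru(cod)(2-methylallyl)2], 1,3-bis[1-(naphthalen-1-yl)ethyl]-4,5-dihydroimidazolium tetrafluoroborate (the enantiomer that gives the 2S series) and KOtBu under H2. This comes back to the route at 8; any alcohol formed by over-reduction is 9 and enters step 6 with it.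

Step 13. Slow transmetalation and reductive elimination at the di-ortho-oxygenated aryl bromide, with protodemetalation of the heteroarylzinc, could stall the coupling. The fallback closes the furan ring at the union instead of coupling a finished benzofuran, and sets out from 11 and 18. Bromine–lithium exchange on 11 (n-BuLi, THF, −78 °C) gives [(2S)-7-(benzyloxy)-5-methoxy-2-phenyl-3,4-dihydro-2H-chromen-8-yl]lithium F3, which is quenched with DMF to (2S)-7-(benzyloxy)-5-methoxy-2-phenyl-3,4-dihydro-2H-chromene-8-carbaldehyde F4. Seyferth–Gilbert homologation with the Ohira–Bestmann reagent (dimethyl (1-diazo-2-oxopropyl)phosphonate, K2CO3, MeOH) gives (2S)-7-(benzyloxy)-8-ethynyl-5-methoxy-2-phenyl-3,4-dihydro-2H-chromene F5. Separately, 18 is freed of its methoxymethyl group (HCl, MeOH, 25 °C) to 2-iodo-3-methoxy-4-methyl-5-{[tri(propan-2-yl)silyl]oxy}phenol F6. Sonogashira coupling of F5 with F6 (PdCl2(PPh3)2, CuI, Et3N, DMF, 60 °C) gives 2-{[(2S)-7-(benzyloxy)-5-methoxy-2-phenyl-3,4-dihydro-2H-chromen-8-yl]ethynyl}-3-methoxy-4-methyl-5-{[tri(propan-2-yl)silyl]oxy}phenol F7, which should cyclise in the same flask (5-endo-dig) and so come back to the route at 23.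

Step 6. The C4 cation may be trapped by the electron-rich ring A of a second molecule (Friedel–Crafts oligomerisation) or lose a proton to the flav-3-ene before hydride transfer. The fallback replaces the cationic deoxygenation by a radical one (Barton–McCombie) and sets out from 9, isolated after the borohydride stage. Treatment with NaH, CS2 and MeI in THF gives O-[(2S)-7-(benzyloxy)-5-methoxy-2-phenyl-3,4-dihydro-2H-chromen-4-yl] S-methyl carbonodithioate F8, and Bu3SnH with AIBN in toluene at 90 °C should return to the route at 10.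

**Further compounds**

F1 | step 5 | 1-[4-(benzyloxy)-2-fluoro-6-methoxyphenyl]-3-phenylpropane-1,3-dione | O=C(CC(=O)c1ccccc1)c1c(OC)cc(OCc2ccccc2)cc1F
F2 | step 5 | 7-(benzyloxy)-5-methoxy-2-phenyl-4H-chromen-4-one | COc1cc(OCc2ccccc2)cc2oc(-c3ccccc3)cc(=O)c12
F3 | step 13 | [(2S)-7-(benzyloxy)-5-methoxy-2-phenyl-3,4-dihydro-2H-chromen-8-yl]lithium | COc1cc(OCc2ccccc2)c([Li])c2c1CC[C@@H](c1ccccc1)O2
F4 | step 13 | (2S)-7-(benzyloxy)-5-methoxy-2-phenyl-3,4-dihydro-2H-chromene-8-carbaldehyde | COc1cc(OCc2ccccc2)c(C=O)c2c1CC[C@@H](c1ccccc1)O2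
F5 | step 13 | (2S)-7-(benzyloxy)-8-ethynyl-5-methoxy-2-phenyl-3,4-dihydro-2H-chromene | COc1cc(OCc2ccccc2)c(C#C)c2c1CC[C@@H](c1ccccc1)O2
F6 | step 13 | 2-iodo-3-methoxy-4-methyl-5-{[tri(propan-2-yl)silyl]oxy}phenol | COc1c(C)c(O[Si](C(C)C)(C(C)C)C(C)C)cc(O)c1I
F7 | step 13 | 2-{[(2S)-7-(benzyloxy)-5-methoxy-2-phenyl-3,4-dihydro-2H-chromen-8-yl]ethynyl}-3-methoxy-4-methyl-5-{[tri(propan-2-yl)silyl]oxy}phenol | COc1cc(OCc2ccccc2)c(C#Cc2c(O)cc(O[Si](C(C)C)(C(C)C)C(C)C)c(C)c2OC)c2c1CC[C@@H](c1ccccc1)O2
F8 | step 6 | O-[(2S)-7-(benzyloxy)-5-methoxy-2-phenyl-3,4-dihydro-2H-chromen-4-yl] S-methyl carbonodithioate | COc1cc(OCc2ccccc2)cc2c1C(OC(=S)SC)C[C@@H](c1ccccc1)O2
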